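## Retrosynthetic overview

1. Numbering is that of 1-benzoxepine and is kept for the same atoms in every precursor. Ring B is O1–C2–C3=C4–C5–C5a–C9a. Ring A is C5a–C6(CH3)2–C7(Br)–C8–C9–C9a(CH3).
2. The target comes from its C3 methyl ester (last step: CO2CH3 to CH2OH). The ester comes from an acyclic diene by cutting C6–C5a and C9a–O1 in one operation. Ring A closes first and ring B closes last, both in the key step.
3. Enabling feature: C6 (quaternary, next to C7–Br), C5a and C9a (fully substituted, bears O1) are contiguous and trans-related. This is the retron of an anti addition of a C6/C7 bromiranium carbon and of O1 across an E C5a=C9a alkene. The C3=C4 bond of ring B holds the C2 oxygen cis to C5, within reach of C9a, and the ester on C3 keeps this alkene and the C2–O bond inert.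
4. The acyclic precursor comes from a C4–C5 union of a C10 epoxygeranyl bromide with a C4 bromoalkynyl silyl ether. Syn addition of H and CO2CH3 across C3≡C4 follows, then conversion of the epoxide into a bromohydrin ester.
5. Stereocentres: C2 comes from (S)-glyceraldehyde acetonide, and C7 from a Shi epoxide that bromide inverts. C5a and C9a are set from C7 in the key step. The temporary rings (dioxolane, oxirane) are opened before it.

Key step: step 13

Remark on the structure: the SMILES reads as (2R,5aS,7S,9aS), with a trans ring fusion, axial C9a–CH3, equatorial C7–Br, and CH2Br cis to the C9a methyl group.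

Assumption: compounds 1 and 6 and all reagents under Conditions are purchased.

## Route

Step 1
Reactants: 1 (4S)-2,2-dimethyl-1,3-dioxolane-4-carbaldehyde
Product: 2 (4R)-4-ethynyl-2,2-dimethyl-1,3-dioxolane
Conditions: dimethyl (1-diazo-2-oxopropyl)phosphonate, K2CO3, MeOH, 0 °C → rt
Reagents that add atoms: dimethyl (1-diazo-2-oxopropyl)phosphonate, CC(=O)C(=[N+]=[N-])P(=O)(OC)OC
Why: Ohira–Bestmann alkyne synthesis, in which the diazomethylphosphonate anion freed by methanolysis olefinates the aldehyde and the alkylidene carbene rearranges to the terminal alkyne, while the chiral-pool stereocentre (future C2) is not touched and only its descriptor changes.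

Step 2
Reactants: 2 (4R)-4-ethynyl-2,2-dimethyl-1,3-dioxolane
Product: 3 (2R)-but-3-yne-1,2-diol
Conditions: Dowex 50W-X8 (H+ form), MeOH–H2O, rt
Reagents that add atoms: none
Why: Acid-catalysed hydrolysis of the isopropylidene acetal should free the 1,2-diol without affecting the alkyne or C2.

Step 3
Reactants: 3 (2R)-but-3-yne-1,2-diol
Product: 4 (2R)-1-bromobut-3-yn-2-ol
Conditions: CBr4 (1.05 equiv), PPh3 (1.05 equiv), CH2Cl2, −20 → 0 °C
Reagents that add atoms: tetrabromomethane, BrC(Br)(Br)Br
Why: The Appel bromination is governed by sterics, so the primary hydroxyl should form the alkoxyphosphonium salt and be displaced by bromide (SN2) while the secondary hydroxyl at C2 and its configuration stay.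

Step 4
Reactants: 4 (2R)-1-bromobut-3-yn-2-ol
Product: 5 {[(2R)-1-bromobut-3-yn-2-yl]oxy}(triethyl)silane
Conditions: Et3SiCl, imidazole, CH2Cl2, 0 °C
Reagents that add atoms: chlorotriethylsilane, CC[Si](Cl)(CC)CC
Why: Standard silylation of the only hydroxyl blocks epoxide formation in the basic steps to come and installs the silyl ether that later ends the key step.

Step 5
Reactants: 6 geranyl acetate, (2E)-3,7-dimethylocta-2,6-dien-1-yl acetate
Product: 7 (2E)-5-[(2R)-3,3-dimethyloxiran-2-yl]-3-methylpent-2-en-1-yl acetate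
Conditions: D-fructose-derived Shi ketone (30 mol %), KHSO5 (as 2KHSO5·KHSO4·K2SO4), K2CO3, Bu4NHSO4, Na2B4O7/Na2EDTA buffer, MeCN–CH2(OMe)2, 0 °C
Reagents that add atoms: potassium peroxymonosulfate KHSO5, [K+].[O-]S(=O)(=O)OO
Why: In the Shi asymmetric epoxidation the chiral dioxirane attacks the electron-rich distal alkene (future C6=C7), because the future C5a=C9a alkene is deactivated by the allylic acetate, and the spiro transition state of the D-fructose ketone should set (R) at future C7.

Step 6
Reactants: 7 (2E)-5-[(2R)-3,3-dimethyloxiran-2-yl]-3-methylpent-2-en-1-yl acetate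
Product: 8 (2E)-5-[(2R)-3,3-dimethyloxiran-2-yl]-3-methylpent-2-en-1-ol
Conditions: K2CO3 (20 mol %), MeOH, 0 °C → rt
Reagents that add atoms: none
Why: Base-catalysed transesterification removes the acetate, and the trisubstituted epoxide is inert to these conditions.

Step 7
Reactants: 8 (2E)-5-[(2R)-3,3-dimethyloxiran-2-yl]-3-methylpent-2-en-1-ol
Product: 10 (3R)-3-[(3E)-5-bromo-3-methylpent-3-en-1-yl]-2,2-dimethyloxirane, via allylic mesylate 9 (not isolated)
Conditions: MsCl, Et3N, CH2Cl2, −40 °C; then LiBr, THF, 0 °C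
Reagents that add atoms: lithium bromide, [Li+].[Br-]; methanesulfonyl chloride (atoms only in 9), CS(=O)(=O)Cl
Why: Mesylation followed by SN2 displacement with bromide under non-acidic conditions should give the primary allylic bromide without allylic shift, loss of E geometry or epoxide opening.

Step 8
Reactants: 5 {[(2R)-1-bromobut-3-yn-2-yl]oxy}(triethyl)silane; 10 (3R)-3-[(3E)-5-bromo-3-methylpent-3-en-1-yl]-2,2-dimethyloxirane
Product: 11 {[(2R,6E)-1-bromo-9-[(2R)-3,3-dimethyloxiran-2-yl]-7-methylnon-6-en-3-yn-2-yl]oxy}(triethyl)silane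
Conditions: CuI (20 mol %), K2CO3, DMF, rt, argon
Reagents that add atoms: none
Why: Copper-acetylide allylic substitution at the primary carbon (SN2) forms the C4–C5 bond under conditions too mild for the epoxide, the silyl ether or the unactivated primary bromide; no stereocentre is touched, and the minor enantiomer of 10 becomes a separable diastereomer.

Step 9
Reactants: 11 {[(2R,6E)-1-bromo-9-[(2R)-3,3-dimethyloxiran-2-yl]-7-methylnon-6-en-3-yn-2-yl]oxy}(triethyl)silane
Product: 13 {[(2S,3E,6E)-1-bromo-9-[(2R)-3,3-dimethyloxiran-2-yl]-3-iodo-7-methylnona-3,6-dien-2-yl]oxy}(triethyl)silane, via C3 alkenylstannane 12 (not isolated)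
Conditions: Bu3SnH, PdCl2(PPh3)2 (3 mol %), THF, 0 °C; then I2, CH2Cl2, −20 °C
Reagents that add atoms: iodine, II; tributyltin hydride (tin group only in 12), CCCC[SnH](CCCC)CCCC
Why: Palladium-catalysed syn hydrostannation should put tin on C3, the alkyne carbon next to the electron-withdrawing CH(OSiEt3)CH2Br group, and H on C4, so that C2 and C5 become cis, and iododestannylation keeps this geometry (the C2 descriptor changes only by priority).

Step 10
Reactants: 13 {[(2S,3E,6E)-1-bromo-9-[(2R)-3,3-dimethyloxiran-2-yl]-3-iodo-7-methylnona-3,6-dien-2-yl]oxy}(triethyl)silane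
Product: 14 methyl (2E,5E)-2-[(1R)-2-bromo-1-(triethylsilyloxy)ethyl]-8-[(2R)-3,3-dimethyloxiran-2-yl]-6-methylocta-2,5-dienoate
Conditions: PdCl2(dppf) (5 mol %), CO (1 atm), iPr2NEt, MeOH–DMF, 50 °C
Reagents that add atoms: carbon monoxide, [C-]#[O+]; methanol, CO
Why: Palladium-catalysed methoxycarbonylation of the alkenyl iodide proceeds with retention, so the ester ends trans to C5, and the unactivated alkyl bromide does not add to zerovalent palladium under these conditions.

Step 11
Reactants: 14 methyl (2E,5E)-2-[(1R)-2-bromo-1-(triethylsilyloxy)ethyl]-8-[(2R)-3,3-dimethyloxiran-2-yl]-6-methylocta-2,5-dienoate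
Product: 15 methyl (2E,5E,9S)-9-bromo-2-[(1R)-2-bromo-1-(triethylsilyloxy)ethyl]-10-hydroxy-6,10-dimethylundeca-2,5-dienoate
Conditions: Li2NiBr4 (0.4 M in THF), 0 °C → rt; pH 7 buffer
Reagents that add atoms: dilithium tetrabromonickelate Li2NiBr4, [Li+].[Li+].[Ni+2].[Br-].[Br-].[Br-].[Br-]
Why: Near-neutral SN2 opening of the trisubstituted epoxide by soft bromide should take place at the less hindered secondary carbon C7 with inversion, turning the (R)-epoxide into the (S)-bromide and freeing the tertiary C6 alcohol.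

Step 12
Reactants: 15 methyl (2E,5E,9S)-9-bromo-2-[(1R)-2-bromo-1-(triethylsilyloxy)ethyl]-10-hydroxy-6,10-dimethylundeca-2,5-dienoate
Product: 16 methyl (2E,5E,9S)-9-bromo-2-[(1R)-2-bromo-1-(triethylsilyloxy)ethyl]-6,10-dimethyl-10-(2,3,5,6-tetrafluorobenzoyloxy)undeca-2,5-dienoate
Conditions: 2,3,5,6-tetrafluorobenzoyl chloride, DMAP (20 mol %), Et3N, CH2Cl2, 0 °C → rt
Reagents that add atoms: 2,3,5,6-tetrafluorobenzoyl chloride, O=C(Cl)c1c(F)c(F)cc(F)c1F
Why: DMAP-catalysed acyl transfer to the only free hydroxyl installs an electron-poor aroate as nucleofuge on C6 without touching C7.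

Step 13
Reactants: 16 methyl (2E,5E,9S)-9-bromo-2-[(1R)-2-bromo-1-(triethylsilyloxy)ethyl]-6,10-dimethyl-10-(2,3,5,6-tetrafluorobenzoyloxy)undeca-2,5-dienoate
Product: 20 methyl (2R,5aS,7S,9aS)-7-bromo-2-(bromomethyl)-6,6,9a-trimethyl-2,5,5a,6,7,8,9,9a-octahydro-1-benzoxepine-3-carboxylate, via bromiranium ion 17 (not isolated), via monocyclic cation 18 (not isolated), via silyloxonium ion 19 (not isolated)
Conditions: Et3SiOTf (20 mol %), 2,6-di-tert-butyl-4-methylpyridine (30 mol %), CH2Cl2 (0.005 M), −78 → −30 °C; aq. NaHCO3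
Reagents that add atoms: none
Why: Et3SiOTf silylates the carbonyl oxygen of the electron-poor aroate, the only ester on a tertiary carbon, and the C6–O bond ionises with anchimeric help from the anti C7–Br, so that bromiranium ion 17 forms with C7 untouched; the closest known reaction type is the bromonium-initiated cation–olefin (polyene) cyclisation with oxygen termination, in its enantiospecific form in which a Lewis acid ionises an enantiopure bromohydrin ester. Ring A closes first: C5a of the E-configured C5a=C9a alkene attacks C6 anti to bromine through a chair (6-endo at the bromiranium, 6-endo-trig at the alkene) and gives the tertiary C9a cation 18. Ring B closes last: the silyl ether oxygen on C2 captures C9a on the face opposite to the new C6–C5a bond (7-endo-trig with respect to the former alkene), and silyloxonium ion 19 returns Et3Si+ to triflate, so the promoter is regenerated and no proton is set free. C5a is controlled by C7, because anti opening of 17 forces bromine into the equatorial position of the chair and thereby selects one alkene face, and C9a is controlled by the E geometry plus the anti addition, which gives the trans ring fusion with axial CH3; C2 and C7 are carried through. The step needs one ionisable C–O bond, one nucleophilic alkene and one oxygen within reach: the C3 ester makes C3=C4 electron-poor and the allylic C2–O bond non-ionisable, C3=C4 could only close a four- or five-membered ring, and on this alkene the C2 oxygen is cis to C5 whereas the ester carbonyl is trans and cannot reach C9a. The hindered pyridine removes traces of acid that would protonate C5a=C9a, and high dilution suppresses bromonium transfer between molecules, the only path that could erode C7.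

Step 14
Reactants: 20 methyl (2R,5aS,7S,9aS)-7-bromo-2-(bromomethyl)-6,6,9a-trimethyl-2,5,5a,6,7,8,9,9a-octahydro-1-benzoxepine-3-carboxylate
Product: 21 [(2R,5aS,7S,9aS)-7-bromo-2-(bromomethyl)-6,6,9a-trimethyl-2,5,5a,6,7,8,9,9a-octahydro-1-benzoxepin-3-yl]methanol
Conditions: iBu2AlH (2.5 equiv), CH2Cl2, −78 °C; MeOH, then aq. KNaC4H4O6, −78 °C → rt
Reagents that add atoms: none
Why: The 1,2-reduction of the enoate with iBu2AlH gives the allylic alcohol, leaves both alkyl bromides alone, and the cold quench keeps the aluminium alkoxide from displacing the neighbouring CH2Br.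

## Compound list

1 | (4S)-2,2-dimethyl-1,3-dioxolane-4-carbaldehyde | O=C[C@@H]1COC(C)(C)O1 | starting material
2 | (4R)-4-ethynyl-2,2-dimethyl-1,3-dioxolane | C#C[C@@H]1COC(C)(C)O1 | intermediate
3 | (2R)-but-3-yne-1,2-diol | C#C[C@@H](O)CO | intermediate
4 | (2R)-1-bromobut-3-yn-2-ol | C#C[C@@H](O)CBr | intermediate
5 | {[(2R)-1-bromobut-3-yn-2-yl]oxy}(triethyl)silane | C#C[C@@H](O[Si](CC)(CC)CC)CBr | intermediate
6 | geranyl acetate, (2E)-3,7-dimethylocta-2,6-dien-1-yl acetate | CC(C)=CCC/C(C)=C/COC(C)=O | starting material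
7 | (2E)-5-[(2R)-3,3-dimethyloxiran-2-yl]-3-methylpent-2-en-1-yl acetate | CC1(C)O[C@@H]1CC/C(C)=C/COC(C)=O | intermediate
8 | (2E)-5-[(2R)-3,3-dimethyloxiran-2-yl]-3-methylpent-2-en-1-ol | CC1(C)O[C@@H]1CC/C(C)=C/CO | intermediate
9 | (2E)-5-[(2R)-3,3-dimethyloxiran-2-yl]-3-methylpent-2-en-1-yl methanesulfonate (not isolated) | CC1(C)O[C@@H]1CC/C(C)=C/COS(C)(=O)=O | intermediate
10 | (3R)-3-[(3E)-5-bromo-3-methylpent-3-en-1-yl]-2,2-dimethyloxirane | CC1(C)O[C@@H]1CC/C(C)=C/CBr | intermediate
11 | {[(2R,6E)-1-bromo-9-[(2R)-3,3-dimethyloxiran-2-yl]-7-methylnon-6-en-3-yn-2-yl]oxy}(triethyl)silane | CC1(C)O[C@@H]1CC/C(C)=C/CC#C[C@@H](O[Si](CC)(CC)CC)CBr | intermediate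
12 | tributyl[(2S,3E,6E)-1-bromo-9-[(2R)-3,3-dimethyloxiran-2-yl]-7-methyl-2-(triethylsilyloxy)nona-3,6-dien-3-yl]stannane (not isolated) | CC1(C)O[C@@H]1CC/C(C)=C/C/C=C(/[Sn](CCCC)(CCCC)CCCC)[C@@H](O[Si](CC)(CC)CC)CBr | intermediate
13 | {[(2S,3E,6E)-1-bromo-9-[(2R)-3,3-dimethyloxiran-2-yl]-3-iodo-7-methylnona-3,6-dien-2-yl]oxy}(triethyl)silane | CC1(C)O[C@@H]1CC/C(C)=C/C/C=C(/I)[C@@H](O[Si](CC)(CC)CC)CBr | intermediate
14 | methyl (2E,5E)-2-[(1R)-2-bromo-1-(triethylsilyloxy)ethyl]-8-[(2R)-3,3-dimethyloxiran-2-yl]-6-methylocta-2,5-dienoate | CC1(C)O[C@@H]1CC/C(C)=C/C/C=C(/C(=O)OC)[C@@H](O[Si](CC)(CC)CC)CBr | intermediate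
15 | methyl (2E,5E,9S)-9-bromo-2-[(1R)-2-bromo-1-(triethylsilyloxy)ethyl]-10-hydroxy-6,10-dimethylundeca-2,5-dienoate | CC(C)(O)[C@@H](Br)CC/C(C)=C/C/C=C(/C(=O)OC)[C@@H](O[Si](CC)(CC)CC)CBr | intermediate
16 | methyl (2E,5E,9S)-9-bromo-2-[(1R)-2-bromo-1-(triethylsilyloxy)ethyl]-6,10-dimethyl-10-(2,3,5,6-tetrafluorobenzoyloxy)undeca-2,5-dienoate | CC(C)(OC(=O)c1c(F)c(F)cc(F)c1F)[C@@H](Br)CC/C(C)=C/C/C=C(/C(=O)OC)[C@@H](O[Si](CC)(CC)CC)CBr | intermediate
17 | bromiranium ion bridging C6 and C7 of the open chain, C7 configured as in 16, all other groups as in 16 (not isolated) | CC1(C)[Br+][C@H]1CC/C(C)=C/C/C=C(/C(=O)OC)[C@@H](O[Si](CC)(CC)CC)CBr | intermediate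
18 | monocyclic tertiary C9a carbocation, ring A closed, (5aR,7S), side chain on C5a unchanged (not isolated) | CC1(C)[C@@H](Br)CC[C+](C)[C@H]1C/C=C(/C(=O)OC)[C@@H](O[Si](CC)(CC)CC)CBr | intermediate
19 | O1-triethylsilyl oxonium ion of 20, both rings closed (not isolated) | CC1(C)[C@@H](Br)CC[C@]2(C)[O+]([Si](CC)(CC)CC)[C@@H](CBr)C(C(=O)OC)=CC[C@@H]12 | intermediate
20 | methyl (2R,5aS,7S,9aS)-7-bromo-2-(bromomethyl)-6,6,9a-trimethyl-2,5,5a,6,7,8,9,9a-octahydro-1-benzoxepine-3-carboxylate | CC1(C)[C@@H](Br)CC[C@]2(C)O[C@@H](CBr)C(C(=O)OC)=CC[C@@H]12 | intermediate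
21 | [(2R,5aS,7S,9aS)-7-bromo-2-(bromomethyl)-6,6,9a-trimethyl-2,5,5a,6,7,8,9,9a-octahydro-1-benzoxepin-3-yl]methanol | CC1(C)[C@@H](Br)CC[C@]2(C)O[C@@H](CBr)C(CO)=CC[C@@H]12 | target

## Step count and risks

Total step count: 14.

Longest linear sequence: 11 steps (steps 1–4 and 8–14). The second branch (steps 5–7) joins at step 8.

**Most likely to fail, first: step 13.**
- Loss of a proton from the C9a cation may outrun capture by the hindered silyl ether oxygen. Each such event also consumes the silyl promoter. Ionisation of the β-bromo tertiary ester may be sluggish.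
- The fallback sets out from 16 and changes both the terminating nucleophile and the mode of activation.
- The silyl ether is cleaved with HF·pyridine in THF at 0 °C. This gives the hydroxy aroate methyl (2E,5E,9S)-9-bromo-2-[(1R)-2-bromo-1-hydroxyethyl]-6,10-dimethyl-10-(2,3,5,6-tetrafluorobenzoyloxy)undeca-2,5-dienoate F1.
- F1 is treated with Me2AlOTf (3 equiv) in CH2Cl2 at −78 °C. The alcohol becomes a small aluminium alkoxide, the aluminium Lewis acid ionises the aroate, and every proton released is destroyed by an Al–CH3 bond.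
- The same bromiranium, ring A, ring B sequence should follow, and the route is rejoined at 20.

**Second: step 9.**
- The bulky OSiEt3 group may steer tin to C4, so regioselectivity of the hydrostannation may be poor. Slow radical reduction of the alkyl bromide by the stannane is a further risk.
- The fallback sets out from 11 and uses the free hydroxyl as a small, coordinating directing group.
- Buffered HF·pyridine/pyridine in THF gives the propargylic alcohol (2R,6E)-1-bromo-9-[(2R)-3,3-dimethyloxiran-2-yl]-7-methylnon-6-en-3-yn-2-ol F2.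
- Palladium-catalysed hydrostannation, proximal to the hydroxyl, gives (2S,3E,6E)-1-bromo-9-[(2R)-3,3-dimethyloxiran-2-yl]-7-methyl-3-(tributylstannyl)nona-3,6-dien-2-ol F3.
- Iodine converts F3 into (2S,3E,6E)-1-bromo-9-[(2R)-3,3-dimethyloxiran-2-yl]-3-iodo-7-methylnona-3,6-dien-2-ol F4.
- Et3SiCl/imidazole brings the material back to the route at 13.

**Third: step 11.**
- Bromide may attack the tertiary epoxide carbon, or the epoxide may rearrange under Lewis acid.
- The fallback sets out from 14 and uses the other regiochemistry on purpose, because both bromohydrins lead to the same bromiranium ion.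
- Opening at the tertiary carbon with MgBr2·OEt2 in Et2O gives methyl (2E,5E,9R)-10-bromo-2-[(1R)-2-bromo-1-(triethylsilyloxy)ethyl]-9-hydroxy-6,10-dimethylundeca-2,5-dienoate F5, with the C7 oxygen retained.
- Tf2O and 2,6-di-tert-butyl-4-methylpyridine in CH2Cl2 at −78 °C give its secondary triflate, methyl (2E,5E,9R)-10-bromo-2-[(1R)-2-bromo-1-(triethylsilyloxy)ethyl]-6,10-dimethyl-9-(trifluoromethylsulfonyloxy)undeca-2,5-dienoate F6.
- On warming, F6 should ionise with participation of the neighbouring tertiary bromine from the back side of C7. This inverts C7 exactly as in step 11 and gives ion 17.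
- The cascade then follows. Steps 11 and 12 are bypassed and the route is rejoined at 20.

## Further compounds

F1 | step 13 | methyl (2E,5E,9S)-9-bromo-2-[(1R)-2-bromo-1-hydroxyethyl]-6,10-dimethyl-10-(2,3,5,6-tetrafluorobenzoyloxy)undeca-2,5-dienoate | CC(C)(OC(=O)c1c(F)c(F)cc(F)c1F)[C@@H](Br)CC/C(C)=C/C/C=C(/C(=O)OC)[C@@H](O)CBr
F2 | step 9 | (2R,6E)-1-bromo-9-[(2R)-3,3-dimethyloxiran-2-yl]-7-methylnon-6-en-3-yn-2-ol | CC1(C)O[C@@H]1CC/C(C)=C/CC#C[C@@H](O)CBr
F3 | step 9 | (2S,3E,6E)-1-bromo-9-[(2R)-3,3-dimethyloxiran-2-yl]-7-methyl-3-(tributylstannyl)nona-3,6-dien-2-ol | CC1(C)O[C@@H]1CC/C(C)=C/C/C=C(/[Sn](CCCC)(CCCC)CCCC)[C@@H](O)CBr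
F4 | step 9 | (2S,3E,6E)-1-bromo-9-[(2R)-3,3-dimethyloxiran-2-yl]-3-iodo-7-methylnona-3,6-dien-2-ol | CC1(C)O[C@@H]1CC/C(C)=C/C/C=C(/I)[C@@H](O)CBr
F5 | step 11 | methyl (2E,5E,9R)-10-bromo-2-[(1R)-2-bromo-1-(triethylsilyloxy)ethyl]-9-hydroxy-6,10-dimethylundeca-2,5-dienoate | CC(C)(Br)[C@H](O)CC/C(C)=C/C/C=C(/C(=O)OC)[C@@H](O[Si](CC)(CC)CC)CBr
F6 | step 11 | methyl (2E,5E,9R)-10-bromo-2-[(1R)-2-bromo-1-(triethylsilyloxy)ethyl]-6,10-dimethyl-9-(trifluoromethylsulfonyloxy)undeca-2,5-dienoate | CC(C)(Br)[C@H](OS(=O)(=O)C(F)(F)F)CC/C(C)=C/C/C=C(/C(=O)OC)[C@@H](O[Si](CC)(CC)CC)CBr
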